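The runs come from a simulation with made-up constants.

Larch, the earlier run with half the coupling partner of ash, reads 50% right-handed substrate against 38% left-handed substrate at 12.0 h, so this is a kinetic resolution.

the same everywhere: left-handed substrate 20 mM; right-handed substrate 20 mM

| run | coupling partner | protic impurity | precatalyst | remark | time |
|---|---|---|---|---|---|
| ash | 60 mM | 2 mM | 2 mM | the very flask that is asked about, followed so far |  |
| larch | 30 mM | 2 mM | 2 mM | run made earlier |  |
| flask | 60.0 mM | 2.00 mM | 2.0 mM |  | 30 h |

| run | time / h | right-handed substrate / % | left-handed substrate / % | left-handed product / % |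
|---|---|---|---|---|
| ash | 0.200 | 49 | 51 | 0 |
| ash | 0.500 | 49 | 52 | 0 |
| ash | 1.00 | 50 | 49 | 0 |
| ash | 1.50 | 51 | 48 | 1 |
| ash | 2.00 | 48 | 47 | 2 |
| ash | 3.00 | 49 | 45 | 6 |
| ash | 4.00 | 49 | 42 | 9 |
| larch | 1.50 | 48 | 50 | 3 |
| larch | 3.00 | 48 | 48 | 4 |
| larch | 5.00 | 48 | 46 | 3 |
| larch | 6.00 | 51 | 43 | 5 |
| larch | 8.00 | 51 | 39 | 6 |
| larch | 10.0 | 50 | 37 | 11 |
| larch | 12.0 | 50 | 38 | 13 |

(readings scatter by 1.5 percentage points)

1. whether the excess of right-handed substrate over left-handed substrate among what is left of the two reaches 80% by 30 h (no / yes)
2. the highest excess of right-handed substrate over left-handed substrate among what is left of the two up to 30 h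

- free catalyst is single-handed; left-handed substrate and right-handed substrate are mirror images of each other, charged as a racemate, each of them at the stated concentration
- the analysis behind the earlier runs scatters by 1.5 percentage points, standard deviation

Fold the excess into one number. Call ln([right-handed substrate]/[left-handed substrate]) the lead. An excess of 80% needs a lead of 2.20. In ash the lead grew by 0.0665 /h between 2.00 h and 4.00 h, a reading with wide scatter. That gives 0.909. This is the reach, the lead built in 30 h at that pace divided by the lead needed. Above one, that pace gets there.

Is one pace enough? Test it on larch. Its lead grew by 0.0238 /h up to 5.00 h, then by 0.0517 /h up to 10.0 h, about twice as fast. So the pace in larch reads as climbing, though the scatter is wide, and if ash climbs too, its reach reads low. I commit to yes, narrowly.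

The forecast differs. It says no, with a top of 67%, and puts the target beyond its estimate “unless the catalyst keeps building up”.

Ash gives yes: the excess reaches 80% at 22.0 h, and its highest value up to 30 h is 91.6%.

    coupling partner + precatalyst → free catalyst + spent reagent (k = 3.60 /M/h)
    free catalyst + right-handed substrate ⇌ catalyst intermediate B (K = 35.0 /M, k = 17000 /M/h)
    coupling partner + free catalyst → spent catalyst (k = 0.740 /M/h)
    coupling partner + protic impurity → quenched reagent (k = 7.00 /M/h)
    coupling partner + catalyst intermediate A → free catalyst + left-handed product (k = 43.0 /M/h)
    free catalyst + left-handed substrate ⇌ catalyst intermediate A (K = 120 /M, k = 2300 /M/h)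
    coupling partner + catalyst intermediate B → free catalyst + right-handed product (k = 11.0 /M/h)

Counted with the lead at that top, the reach of ash is 1.43, against 0.909. In ash, between 3.00 h and 15.0 h, precatalyst fell from 53.5% to 7.33% of the catalyst charged, free catalyst rose from 12.9% to 38.4% of the catalyst charged, and left-handed substrate fell from 43.8% to 11.3% of the two substrates charged together. At 30.0 h left-handed substrate stood at 1.59% and right-handed product at 12.4% of the two substrates charged together, and spent catalyst at 28.2% of the catalyst charged.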